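In a closed stirred flask or a stirred flow tank the same charge meets two competing couplings, and what the vessel changes is the level of second end groups at the moment the first end groups react.

| flask | first end groups | second end groups | protic impurity | remark | time |
|---|---|---|---|---|---|
| east | 0.80 M | 0.816 M | 0.16 M | run made earlier |  |
| north-west | 0.54 M | 0.816 M | 0.16 M | run made earlier |  |
| north | 1.2 M | 0.816 M | 0.16 M | run made earlier |  |
| south-west | 0.80 M | 1.6 M | 0.16 M | run made earlier |  |
| ash | 0.80 M | 0.816 M | 0.160 M | everything together in a closed stirred flask, run for 15 h | 15 h |
| elm | 0.80 M | 0.816 M | 0.160 M | one stirred flow tank at steady state, fed with the mixture as stated, mean residence time 75.0 h |  |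
| larch | 0.80 M (fed, over 12.0 h) | 0.816 M | 0.160 M | a stirred flask in which first end groups is dosed at a steady rate over 12.0 h without added volume, worked up at 15 h | 15 h |
| oak | 0.80 M | 0.816 M | 0.160 M | one stirred flow tank at steady state, fed with the mixture as stated, mean residence time 15 h |  |

| run | time / h | links / % | first end groups / % |
|---|---|---|---|
| east | 0.833 | 23 | 6 |
| east | 2.50 | 24 | 2 |
| east | 4.00 | 25 | 5 |
| east | 6.00 | 22 | 6 |
| east | 10.0 | 21 | 3 |
| east | 12.0 | 23 | 6 |
| east | 15.0 | 21 | 5 |
| north-west | 1.33 | 33 | 0 |
| north-west | 2.00 | 34 | 0 |
| north-west | 3.00 | 30 | 2 |
| north-west | 4.00 | 28 | 0 |
| north-west | 6.00 | 28 | 0 |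
| north-west | 10.0 | 26 | 0 |
| north-west | 15.0 | 26 | 4 |
| north | 2.00 | 17 | 33 |
| north | 4.00 | 16 | 34 |
| north | 6.00 | 13 | 33 |
| north | 8.00 | 11 | 34 |
| north | 10.0 | 11 | 35 |
| north | 12.0 | 15 | 30 |
| north | 15.0 | 17 | 34 |
| south-west | 3.00 | 48 | 5 |
| south-west | 6.00 | 47 | 2 |
| south-west | 10.0 | 40 | 0 |
| south-west | 12.0 | 43 | 0 |
| south-west | 15.0 | 39 | 1 |

(scatter of a reading: 2 percentage points)

- the set-up with the highest amount of links at the outlet or at the end, in percent of the first end groups put in ("none" if the first two lie within 2 percentage points) (ash / elm / larch / oak / none)
- amount of links at the outlet or at the end, in percent of the first end groups put in, ash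
- amount of links at the outlet or at the end, in percent of the first end groups put in, elm
- amount of links at the outlet or at the end, in percent of the first end groups put in, larch
- amount of links at the outlet or at the end, in percent of the first end groups put in, oak

- the stated concentrations are those of everything mixed, before any reaction; amounts are the same in each set-up
- steps under discussion: first end groups + second end groups -> links; links <-> isomer of the product; second end groups + protic impurity -> quenched reagent; first end groups + second end groups -> rings
- the feed brings no volume worth counting
- the earlier runs were made in a closed, stirred flask

Let B be the concentration of second end groups at a given moment. The share of reacting first end groups that becomes links, the selectivity, climbs with B: at its first sample south-west, charged at 1.6 M, reads 48% links, while east, charged at 0.816 M, reads 23%. I compare the two rates at one moment and suppose that the step to rings does not slow as B falls, which gives a share of B/(B+X). Second end groups fall one for one with first end groups, so in south-west B runs from its charge down to about 0.800 M and averages 1.20 M, and the reading there gives X = 1.30 M. This X is the crossover level, the level of second end groups at which links and rings form equally fast.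

East checks it, being a different run: its average of 0.416 M gives a share of 24.2% against the 23% read, and that average lies lower than X, so rings lead there. As B drifts down, the comparison tips further towards rings, so a vessel is worth the level it holds.

Ash repeats the east recipe, so I take the east reading at 15.0 h, 21%. A tank works at its outlet level of second end groups, and the feed holds a surplus of them over first end groups of 0.0160 M, which is far lower than X and lower than the impurity charged, so I use that surplus as a rough guide only, and with the quench left out of the count it gives me 1.22%. In larch I suppose that the long dosing lets the impurity take its whole 0.160 M; that leaves 0.656 M of second end groups, less than the 0.80 M dosed, with an average level of 0.328 M, so I reckon 16.5% before any fading.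

The forecast puts ash first, with ash 21.5%, elm 0.5%, larch 18% and oak 2%. It works with a crossover of 1.25 M, and of the tanks it says “these run at near-zero B, so selectivity collapses to a few percent or less”. My larch figure lies lower than its own.

The flask gives ash first, with ash 20.4%, elm 0.0518%, larch 15.8% and oak 0.368%.

    first end groups + second end groups → links (k = 0.0603 M⁻¹ min⁻¹)
    links ⇌ isomer of the product (K = 0.330, k = 5.65 × 10⁻⁴ min⁻¹)
    second end groups + protic impurity → quenched reagent (k = 0.0522 M⁻¹ min⁻¹)
    first end groups + second end groups → rings, rate k4*[first end groups] as long as [second end groups] is above zero (k = 0.0584 min⁻¹)

At the charge of ash, a first end group meets the step to links at 0.0492 min⁻¹ and the step to rings at 0.0584 min⁻¹, so links run slower from the first moment, and ash ends at 20.4%. Reckoned with the crossover level of 1.30 M, a reading from south-west, larch stood at 16.5% and holds 15.8%, and oak, with the quench left out of the count, stood at 1.22% and holds 0.368%.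

All runs stem from a simulated flask from invented constants, and the scatter is random.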